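**Retrosynthetic overview**

1. The plan rests on the N–CH–CH2–C–O unit of ring B: the ring nitrogen, the CH that carries lactone E, the ring CH2, and the quaternary carbon shared by rings B, C and D with its lactone D oxygen form a γ-amino alcohol, which is an isoxazolidine with its N–O bond cut.
2. Key disconnection: (3+2) cycloaddition of the Z-nitrone 10 of the lactone E aldehyde onto the exocyclic α-methylene ketone 21 of ring C forms the CH–CH2 bond and the quaternary C–O bond in spiro-isoxazolidine 22.
3. Enone 21 comes from dioxaspiro enone 13 by ligand-controlled copper-catalysed Et2Zn addition with palladium-catalysed allylic trapping of the zinc enolate. The trapped four-carbon arm is the future ring A, and it forces the α-methylenation onto the other α-carbon.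
4. After the cycloaddition: hydrogenolysis (N–O, N–Bn, O–Bn) and imine closure give ring B; N-alkylation by the arm gives ring A as the enamine; ketal removal, enolate alkylation with an (R)-lactate triflate and lactonisation give ring D; ketone reduction sets the alcohol.
5. Ring order: E (chiral pool) and C (bought) → isoxazolidine (temporary) → B → A → D.

Key step: step 12

Remarks
- Ring letters: A = azepine, B = five-membered nitrogen ring, C = carbocycle, D = fused lactone, E = pendant lactone.
- Assumption: the (R,S,S)-phosphoramidite delivers ethyl to the enone face that gives the (6S) ketone, the mirror image of the sense in which the (S,R,R)-ligand gives (S)-3-ethylcyclohexanone from cyclohex-2-enone (the descriptor changes because the ketal carbon outranks the α-carbon).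
- Assumption: compounds 1, 9, 11, 13, 14 and 29 are bought.

**Route**

Step 1
Reactants: 1 (S)-5-(hydroxymethyl)dihydrofuran-2(3H)-one
Product: 2 (S)-5-[(trityloxy)methyl]dihydrofuran-2(3H)-one
Conditions: TrCl, pyridine, DMAP (cat.), CH2Cl2, rt
Reagents that add atoms: trityl chloride, ClC(c1ccccc1)(c1ccccc1)c1ccccc1
Why: Tritylation of the primary alcohol (SN1-type etherification) installs the bulky group that later directs both enolate reactions of the lactone.

Step 2
Reactants: 2 (S)-5-[(trityloxy)methyl]dihydrofuran-2(3H)-one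
Product: 4 (3R,5S)-3-methyl-5-[(trityloxy)methyl]dihydrofuran-2(3H)-one (trans), via lithium enolate 3 (not isolated)
Conditions: LiN(i-Pr)2, THF, −78 °C; MeI, −78 → −40 °C
Reagents that add atoms: iodomethane, CI
Why: Lactone enolate alkylation; methyl iodide should enter anti to the trityloxymethyl group and give the trans lactone.

Step 3
Reactants: 4 (3R,5S)-3-methyl-5-[(trityloxy)methyl]dihydrofuran-2(3H)-one
Product: 6 (3S,5S)-3-methyl-5-[(trityloxy)methyl]dihydrofuran-2(3H)-one (cis), via lithium enolate 5 (not isolated)
Conditions: LiN(i-Pr)2, THF, −78 °C; sat. aq. Na2SO4, −78 °C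
Reagents that add atoms: none
Why: Kinetic protonation of the planar enolate on the face opposite the trityloxymethyl group should turn the methyl cis, which is the lactone E configuration; residual trans isomer is separable and can be resubmitted.

Step 4
Reactants: 6 (3S,5S)-3-methyl-5-[(trityloxy)methyl]dihydrofuran-2(3H)-one
Product: 7 (3S,5S)-5-(hydroxymethyl)-3-methyldihydrofuran-2(3H)-one
Conditions: TsOH·H2O (cat.), MeOH–CH2Cl2, rt
Reagents that add atoms: none
Why: Acid-catalysed methanolysis of the trityl ether (the trityl cation is trapped as methyl trityl ether) frees the primary alcohol without touching the lactone or its α-centre.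

Step 5
Reactants: 7 (3S,5S)-5-(hydroxymethyl)-3-methyldihydrofuran-2(3H)-one
Product: 8 (2S,4S)-4-methyl-5-oxotetrahydrofuran-2-carbaldehyde
Conditions: Dess–Martin periodinane, CH2Cl2, 0 °C → rt
Reagents that add atoms: none
Why: Dess–Martin oxidation under near-neutral conditions should give the α-oxy aldehyde without epimerisation; it is used crude.

Step 6
Reactants: 8 (2S,4S)-4-methyl-5-oxotetrahydrofuran-2-carbaldehyde; 9 N-benzylhydroxylamine
Product: 10 (Z)-N-benzyl-1-[(2S,4S)-4-methyl-5-oxotetrahydrofuran-2-yl]methanimine N-oxide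
Conditions: MgSO4, CH2Cl2, rt
Reagents that add atoms: N-benzylhydroxylamine, ONCc1ccccc1
Why: Condensation of an aldehyde with an N-monosubstituted hydroxylamine gives the aldonitrone, expected as the Z isomer with the lactone anti to the benzyl group.

Step 7
Reactants: 11 (Z)-4-(benzyloxy)but-2-en-1-ol
Product: 12 (Z)-4-(benzyloxy)but-2-en-1-yl acetate
Conditions: Ac2O, pyridine, DMAP (cat.), CH2Cl2, 0 °C → rt
Reagents that add atoms: acetic anhydride, CC(=O)OC(C)=O
Why: Acetylation provides the allylic leaving group for the palladium-catalysed trapping.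

Step 8
Reactants: 13 1,4-dioxaspiro[4.5]dec-6-en-8-one; 14 diethylzinc; 12 (Z)-4-(benzyloxy)but-2-en-1-yl acetate
Product: 16 (6S,7S)-7-[(E)-4-(benzyloxy)but-2-en-1-yl]-6-ethyl-1,4-dioxaspiro[4.5]decan-8-one, via ethylzinc enolate 15 (not isolated)
Conditions: Et2Zn (1.3 equiv), Cu(OTf)2 (2 mol%), (R,S,S)-phosphoramidite [O,O′-(R)-1,1′-binaphthalene-2,2′-diyl N,N-bis((S)-1-phenylethyl)phosphoramidite] (4 mol%), toluene, −30 °C; then 12, Pd(PPh3)4 (4 mol%), 0 °C
Reagents that add atoms: diethylzinc, CC[Zn]CC; (Z)-4-(benzyloxy)but-2-en-1-yl acetate, CC(=O)OC/C=C\COCc1ccccc1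
Why: Copper-catalysed enantioselective 1,4-addition sets the ethyl-bearing centre under ligand control, and the regiodefined zinc enolate is trapped by palladium-catalysed allylic alkylation (Tsuji–Trost type) at the unsubstituted allyl terminus and anti to ethyl, giving the trans 2,3-disubstituted ketone.

Step 9
Reactants: 16 (6S,7S)-7-[(E)-4-(benzyloxy)but-2-en-1-yl]-6-ethyl-1,4-dioxaspiro[4.5]decan-8-one
Product: 17 (6S,7S)-7-[4-(benzyloxy)butyl]-6-ethyl-1,4-dioxaspiro[4.5]decan-8-one
Conditions: H2 (1 atm), Pd/C, pyridine (0.5 equiv), EtOAc, rt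
Reagents that add atoms: none
Why: Alkene hydrogenation in which the amine additive suppresses benzyl ether hydrogenolysis on Pd/C; the arm is saturated before the dipole is introduced.

Step 10
Reactants: 17 (6S,7S)-7-[4-(benzyloxy)butyl]-6-ethyl-1,4-dioxaspiro[4.5]decan-8-one
Product: 19 (6S,7S)-7-[4-(benzyloxy)butyl]-9-[(dimethylamino)methyl]-6-ethyl-1,4-dioxaspiro[4.5]decan-8-one (C9 epimers), via lithium enolate 18 (not isolated)
Conditions: LiN(i-Pr)2, THF, −78 °C; [Me2N=CH2]I, −78 °C → rt
Reagents that add atoms: dimethylmethylideneammonium iodide, C[N+](C)=C.[I-]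
Why: Kinetic deprotonation of a 2-alkylcyclohexanone goes to the unsubstituted α-CH2, so the Mannich reaction places the aminomethyl group on the α-carbon remote from ethyl; the new centre is lost in the next step.

Step 11
Reactants: 19 (6S,7S)-7-[4-(benzyloxy)butyl]-9-[(dimethylamino)methyl]-6-ethyl-1,4-dioxaspiro[4.5]decan-8-one
Product: 21 (6S,7S)-7-[4-(benzyloxy)butyl]-6-ethyl-9-methylidene-1,4-dioxaspiro[4.5]decan-8-one, via methiodide 20 (not isolated)
Conditions: MeI, Et2O, rt; then aq. NaHCO3, CH2Cl2, rt
Reagents that add atoms: none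
Why: Quaternisation and E1cB (Hofmann-type) loss of trimethylamine from the β-ammonio ketone give the exocyclic enone, which is taken directly into the cycloaddition.

Step 12
Reactants: 10 (Z)-N-benzyl-1-[(2S,4S)-4-methyl-5-oxotetrahydrofuran-2-yl]methanimine N-oxide; 21 (6S,7S)-7-[4-(benzyloxy)butyl]-6-ethyl-9-methylidene-1,4-dioxaspiro[4.5]decan-8-one
Product: 22 N-benzyl spiro-isoxazolidine (isoxazolidine C5 is the α-carbon of the ring C ketone with its oxygen trans to ethyl; C3 is R and carries the (2S,4S)-4-methyl-5-oxotetrahydrofuran-2-yl group cis to the ketone carbon)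
Conditions: 10 (1.3 equiv), toluene, 60 °C, freshly prepared 21
Reagents that add atoms: none
Why: This is a concerted, suprafacial (3+2) cycloaddition of the Z-nitrone to the electron-poor 1,1-disubstituted alkene, the known behaviour of nitrones toward α-methylene ketones and lactones, which puts the nitrone oxygen on the substituted α-carbon and the nitrone carbon on the methylene. The isoxazolidine ring closes in one intermolecular event by simultaneous formation of the CH–CH2 bond and the C–O bond, spiro at the α-carbon, so no separate cyclisation mode has to be met. The quaternary C–O centre is set by the enone face: in the chair with ethyl and the side arm equatorial, the axial dioxolane oxygen and the axial hydrogen 1,3 to the methylene carbon block the axial face, so oxygen should enter equatorially, trans to ethyl. The N–CH centre is set by the nitrone face: attack anti to the lactone C–O bond (Felkin–Anh type) gives the required anti N/O relationship to the lactone stereocentre. These two faces combine in the exo transition state, with the ring carbonyl pointing away from nitrogen and only the ring CH2 beneath the N-benzyl group, which places the lactone substituent cis to the ketone carbon on the isoxazolidine. The step therefore needs regio-, facial and exo selectivity, which rest respectively on the carbonyl polarisation of the alkene, on the ketal and the lactone stereocentre, and on the steric and dipole preference for carbonyl-exo; the enone is used fresh because it can dimerise.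

Step 13
Reactants: 22 N-benzyl spiro-isoxazolidine
Product: 24 hydroxy imine with ring B closed (6-ethyl-3a-hydroxy-7-(4-hydroxybutyl)-2-[(2S,4S)-4-methyl-5-oxotetrahydrofuran-2-yl]-3,3a,4,5,6,7-hexahydro-2H-indol-5-one ethylene ketal), via ammonium trifluoroacetate 23 (not isolated)
Conditions: H2 (1 atm), Pd(OH)2/C, CF3CO2H (3 equiv), THF, rt; filter; NaOAc, 4 Å MS, rt → 40 °C; aq. NaHCO3 work-up
Reagents that add atoms: none
Why: Hydrogenolysis cleaves the N–O bond and both benzyl groups while the acid keeps nitrogen protonated, so neither reductive amination nor O-to-N acyl shift onto lactone E can intervene, and in the acetate buffer the ammonium ketone condenses to the five-membered cyclic imine.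

Step 14
Reactants: 24 hydroxy imine with ring B closed
Product: 27 tricyclic enamine (rings A, B and C) with tertiary alcohol and ring C ketal, via primary mesylate 25 (not isolated), via cyclic iminium mesylate 26 (not isolated)
Conditions: MsCl (1.1 equiv), Et3N (3 equiv), CH2Cl2, −20 °C; then MeCN, NaI (cat.), 50 °C
Reagents that add atoms: none
Why: The primary alcohol is mesylated in preference to the hindered tertiary one, and the imine nitrogen then displaces the mesylate (SN2, seven-membered ring); the iminium loses its only α-proton to give the tetrasubstituted enamine, as in known intramolecular N-alkylations of cyclic imines to bicyclic enamines.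

Step 15
Reactants: 27 tricyclic enamine with ring C ketal
Product: 28 tricyclic enamine hydroxy ketone (ring C ketone β to the tertiary alcohol)
Conditions: 1 M HCl, THF, rt; then aq. NaHCO3
Reagents that add atoms: water, O
Why: Acid-catalysed ketal hydrolysis; the enamine is held as its C-protonated iminium salt in acid and returns on neutralisation, and the short, cold exposure limits enolisation toward the ethyl-bearing carbon.

Step 16
Reactants: 29 methyl (R)-lactate
Product: 30 methyl (R)-2-{[(trifluoromethyl)sulfonyl]oxy}propanoate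
Conditions: Tf2O, 2,6-lutidine, CH2Cl2, −78 → 0 °C; used at once
Reagents that add atoms: trifluoromethanesulfonic anhydride, O=S(=O)(OS(=O)(=O)C(F)(F)F)C(F)(F)F
Why: O-Sulfonylation of the α-hydroxy ester proceeds without touching the stereocentre and gives the configurationally defined electrophile.

Step 17
Reactants: 28 tricyclic enamine hydroxy ketone; 30 methyl (R)-2-{[(trifluoromethyl)sulfonyl]oxy}propanoate
Product: 33 keto lactone (rings A to E complete, ring C ketone), via dilithium alkoxide enolate 31 (not isolated), via alkylated alkoxide ester 32 (not isolated)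
Conditions: LiN(SiMe3)2 (2.1 equiv, added to 28), THF, −78 °C; 30 (1.3 equiv), −78 → 0 °C; AcOH quench; then DBU (0.2 equiv), CH2Cl2, rt
Reagents that add atoms: methyl (R)-2-{[(trifluoromethyl)sulfonyl]oxy}propanoate, C[C@@H](OS(=O)(=O)C(F)(F)F)C(=O)OC
Why: Dianion formation (alkoxide, then kinetic enolate at the ring CH2; Fráter–Seebach type, with no β-elimination possible from an alkoxide) is followed by SN2 alkylation with the α-triflyloxy ester with inversion, so the (R)-triflate gives the (R)-configured methyl-bearing carbon; the alkoxide closes lactone D on the cis isomer, and DBU epimerises any trans-alkylated ketone at its α-carbon into the cis-fused lactone, the only arrangement that can lactonise.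

Step 18
Reactants: 33 keto lactone
Product: 34 CNP0154902.3 (target)
Conditions: Li[HB(s-Bu)3] (1.2 equiv), THF, −78 °C; AcOH, −78 °C
Reagents that add atoms: none
Why: The bulky trialkylborohydride should attack the ketone equatorially, on the face opposite the pseudoaxial lactone oxygen 1,3 to the carbonyl, giving the axial alcohol cis to lactone D and trans to ethyl as in equatorial-selective reductions of hindered cyclohexanones; the cold acidic quench prevents translactonisation onto the new alkoxide.

**Compound list**

1 | (S)-5-(hydroxymethyl)dihydrofuran-2(3H)-one | OC[C@@H]1CCC(=O)O1 | starting material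
2 | (S)-5-[(trityloxy)methyl]dihydrofuran-2(3H)-one | O(C[C@@H]1CCC(=O)O1)C(c2ccccc2)(c2ccccc2)c2ccccc2 | intermediate
3 | lithium enolate of 2 | O(C[C@@H]1CC=C([O-])O1)C(c2ccccc2)(c2ccccc2)c2ccccc2.[Li+] | intermediate
4 | (3R,5S)-3-methyl-5-[(trityloxy)methyl]dihydrofuran-2(3H)-one (trans) | O(C[C@@H]1C[C@@H](C)C(=O)O1)C(c2ccccc2)(c2ccccc2)c2ccccc2 | intermediate
5 | lithium enolate of 4 | O(C[C@@H]1CC(C)=C([O-])O1)C(c2ccccc2)(c2ccccc2)c2ccccc2.[Li+] | intermediate
6 | (3S,5S)-3-methyl-5-[(trityloxy)methyl]dihydrofuran-2(3H)-one (cis) | O(C[C@@H]1C[C@H](C)C(=O)O1)C(c2ccccc2)(c2ccccc2)c2ccccc2 | intermediate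
7 | (3S,5S)-5-(hydroxymethyl)-3-methyldihydrofuran-2(3H)-one | OC[C@@H]1C[C@H](C)C(=O)O1 | intermediate
8 | (2S,4S)-4-methyl-5-oxotetrahydrofuran-2-carbaldehyde | O=C[C@@H]1C[C@H](C)C(=O)O1 | intermediate
9 | N-benzylhydroxylamine | ONCc1ccccc1 | starting material
10 | (Z)-N-benzyl-1-[(2S,4S)-4-methyl-5-oxotetrahydrofuran-2-yl]methanimine N-oxide | [O-]/[N+](Cc1ccccc1)=C\[C@@H]1C[C@H](C)C(=O)O1 | intermediate
11 | (Z)-4-(benzyloxy)but-2-en-1-ol | OC/C=C\COCc1ccccc1 | starting material
12 | (Z)-4-(benzyloxy)but-2-en-1-yl acetate | CC(=O)OC/C=C\COCc1ccccc1 | intermediate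
13 | 1,4-dioxaspiro[4.5]dec-6-en-8-one | O=C1C=CC2(CC1)OCCO2 | starting material
14 | diethylzinc | CC[Zn]CC | starting material
15 | ethylzinc enolate of (S)-6-ethyl-1,4-dioxaspiro[4.5]decan-8-one | CC[C@H]1C=C(O[Zn]CC)CCC12OCCO2 | intermediate
16 | (6S,7S)-7-[(E)-4-(benzyloxy)but-2-en-1-yl]-6-ethyl-1,4-dioxaspiro[4.5]decan-8-one | CC[C@H]1[C@H](C/C=C/COCc2ccccc2)C(=O)CCC12OCCO2 | intermediate
17 | (6S,7S)-7-[4-(benzyloxy)butyl]-6-ethyl-1,4-dioxaspiro[4.5]decan-8-one | CC[C@H]1[C@H](CCCCOCc2ccccc2)C(=O)CCC12OCCO2 | intermediate
18 | lithium enolate of 17 (toward C9) | CC[C@H]1[C@H](CCCCOCc2ccccc2)C([O-])=CCC12OCCO2.[Li+] | intermediate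
19 | (6S,7S)-7-[4-(benzyloxy)butyl]-9-[(dimethylamino)methyl]-6-ethyl-1,4-dioxaspiro[4.5]decan-8-one (C9 epimers, centre left undefined) | CC[C@H]1[C@H](CCCCOCc2ccccc2)C(=O)C(CN(C)C)CC12OCCO2 | intermediate
20 | methiodide of 19 | CC[C@H]1[C@H](CCCCOCc2ccccc2)C(=O)C(C[N+](C)(C)C)CC12OCCO2.[I-] | intermediate
21 | (6S,7S)-7-[4-(benzyloxy)butyl]-6-ethyl-9-methylidene-1,4-dioxaspiro[4.5]decan-8-one | CC[C@H]1[C@H](CCCCOCc2ccccc2)C(=O)C(=C)CC12OCCO2 | intermediate
22 | N-benzyl spiro-isoxazolidine joining ring C and the lactone E fragment | CC[C@H]1[C@H](CCCCOCc5ccccc5)C(=O)[C@@]3(C[C@H]([C@@H]4C[C@H](C)C(=O)O4)N(Cc4ccccc4)O3)CC12OCCO2 | intermediate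
23 | ammonium trifluoroacetate of the ring-opened amino ketone (N–O, N–Bn and O–Bn cleaved) | CC[C@H]1[C@H](CCCCO)C(=O)[C@@](O)(C[C@@H]([NH3+])[C@@H]3C[C@H](C)C(=O)O3)CC12OCCO2.[O-]C(=O)C(F)(F)F | intermediate
24 | hydroxy imine with ring B closed, ring C ketal, 4-hydroxybutyl arm | CC[C@H]1[C@H](CCCCO)C2=N[C@@H]([C@@H]3C[C@H](C)C(=O)O3)C[C@@]2(O)CC12OCCO2 | intermediate
25 | primary mesylate of 24 | CC[C@H]1[C@H](CCCCOS(C)(=O)=O)C2=N[C@@H]([C@@H]3C[C@H](C)C(=O)O3)C[C@@]2(O)CC12OCCO2 | intermediate
26 | cyclic iminium mesylate (ring A closed on nitrogen) | CC[C@H]1[C@@H]4CCCC[N+]5=C4[C@@](O)(C[C@@H]5[C@@H]3C[C@H](C)C(=O)O3)CC12OCCO2.CS(=O)(=O)[O-] | intermediate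
27 | tricyclic enamine (rings A, B, C) with tertiary alcohol and ring C ketal | CC[C@H]1C2=C3N(CCCC2)[C@@H]([C@@H]2C[C@H](C)C(=O)O2)C[C@@]3(O)CC12OCCO2 | intermediate
28 | tricyclic enamine hydroxy ketone | CC[C@H]1C2=C3N(CCCC2)[C@@H]([C@@H]2C[C@H](C)C(=O)O2)C[C@@]3(O)CC1=O | intermediate
29 | methyl (R)-lactate | C[C@@H](O)C(=O)OC | starting material
30 | methyl (R)-2-{[(trifluoromethyl)sulfonyl]oxy}propanoate | C[C@@H](OS(=O)(=O)C(F)(F)F)C(=O)OC | intermediate
31 | dilithium alkoxide enolate of 28 | CC[C@H]1C2=C3N(CCCC2)[C@@H]([C@@H]2C[C@H](C)C(=O)O2)C[C@@]3([O-])C=C1[O-].[Li+].[Li+] | intermediate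
32 | lithium alkoxide of the C-alkylated methyl ester (lactonisable epimer shown) | CC[C@H]1C2=C3N(CCCC2)[C@@H]([C@@H]2C[C@H](C)C(=O)O2)C[C@@]3([O-])[C@H]([C@@H](C)C(=O)OC)C1=O.[Li+] | intermediate
33 | keto lactone (rings A to E, ring C ketone) | CC[C@H]1C2=C3N(CCCC2)[C@@H]([C@@H]2C[C@H](C)C(=O)O2)C[C@]32OC(=O)[C@H](C)[C@@H]2C1=O | intermediate
34 | CNP0154902.3 | CC[C@H]1C2=C3N(CCCC2)[C@@H]([C@@H]2C[C@H](C)C(=O)O2)C[C@]32OC(=O)[C@H](C)[C@@H]2[C@@H]1O | target

**Step count**

Total: 18 steps. Longest linear sequence: 12 steps (steps 1–6, 12–15, 17, 18).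

**Three steps most likely to fail**

Step 12. Facial discrimination on either partner or the exo preference may be too weak, so that several of the four spiro-isoxazolidines form, and the enone may dimerise before the dipole adds. Fallback (sets out from aldehyde 8 and enone 21, comes back at imine 24): a stereogenic group on the nitrone nitrogen adds a third control element next to the reacting carbon. Condensation of 8 with N-[(S)-1-phenylethyl]hydroxylamine gives the N-(1-phenylethyl) nitrone F1; cycloaddition with 21 under the step 12 conditions gives the N-(1-phenylethyl) spiro-isoxazolidine F2; the hydrogenolysis and buffered cyclisation of step 13 also remove the 1-phenylethyl group and deliver 24.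

Step 17. Substitution at the secondary triflate by the hindered dianion may lose out to elimination of the triflate or to O-alkylation. Fallback (sets out from 28, comes back at 33): aldol addition, dehydration and hydrogenation in place of the alkylation. Dianion 31 is added to methyl pyruvate at −78 °C and the tertiary alkoxide on ring C closes lactone D, giving the α-hydroxy-α-methyl keto lactone F3 (either carbinol epimer serves). Syn dehydration of the tertiary alcohol into the methyl group with methyl N-(triethylammoniosulfonyl)carbamate gives the α-methylene keto lactone F4. Hydrogenation with RhCl(PPh3)3, which spares the tetrasubstituted enamine, should add hydrogen from the convex face of the cis-fused lactone and give 33 with the methyl group on the ring C side.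

Step 18. Hydride may enter from the lactone face instead of the ethyl face and give mainly the epimeric alcohol. Fallback (sets out from 33, comes back at 34): inversion at carbon instead of reliance on the facial bias. Reduction under the preference that does operate (NaBH4, EtOH–THF, −40 °C) gives the epimeric alcohol F5. Mitsunobu esterification with 4-nitrobenzoic acid (PPh3, diisopropyl azodicarboxylate; the acid keeps the enamine protonated) gives the inverted 4-nitrobenzoate F6. Mild methanolysis (K2CO3 cat., MeOH, 0 °C) releases 34.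

**Further compounds**

F1 | step 12 | (Z)-N-[(S)-1-phenylethyl]-1-[(2S,4S)-4-methyl-5-oxotetrahydrofuran-2-yl]methanimine N-oxide | [O-]/[N+]([C@@H](C)c1ccccc1)=C\[C@@H]1C[C@H](C)C(=O)O1
F2 | step 12 | N-[(S)-1-phenylethyl] spiro-isoxazolidine (analogue of 22) | CC[C@H]1[C@H](CCCCOCc5ccccc5)C(=O)[C@@]3(C[C@H]([C@@H]4C[C@H](C)C(=O)O4)N([C@@H](C)c4ccccc4)O3)CC12OCCO2
F3 | step 17 | α-hydroxy-α-methyl keto lactone (carbinol centre undefined) | CC[C@H]1C2=C3N(CCCC2)[C@@H]([C@@H]2C[C@H](C)C(=O)O2)C[C@]32OC(=O)C(C)(O)[C@@H]2C1=O
F4 | step 17 | α-methylene keto lactone | CC[C@H]1C2=C3N(CCCC2)[C@@H]([C@@H]2C[C@H](C)C(=O)O2)C[C@]32OC(=O)C(=C)[C@@H]2C1=O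
F5 | step 18 | carbinol epimer of 34 | CC[C@H]1C2=C3N(CCCC2)[C@@H]([C@@H]2C[C@H](C)C(=O)O2)C[C@]32OC(=O)[C@H](C)[C@@H]2[C@H]1O
F6 | step 18 | 4-nitrobenzoate of 34 | CC[C@H]1C2=C3N(CCCC2)[C@@H]([C@@H]2C[C@H](C)C(=O)O2)C[C@]32OC(=O)[C@H](C)[C@@H]2[C@@H]1OC(=O)c1ccc(cc1)[N+](=O)[O-]
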